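3 questions stood before me, and I reckoned them from one fraction, that of the right-handed substrate left over:

1. which one finishes higher in share of left-handed product in all that became left-handed product or right-handed product ("neither" within 2 percentage points) (elm / cedar / neither)
2. share of left-handed product in all that became left-handed product or right-handed product, elm
3. share of left-handed product in all that became left-handed product or right-handed product, cedar

| setting | red | grey | elm | cedar |
|---|---|---|---|---|
| left-handed substrate | 0.80 M | 0.80 M | 0.80 M | 0.80 M |
| right-handed substrate | 0.80 M | 0.80 M | 0.80 M | 0.80 M |
| gas | 200 mM (held) | 200 mM (held) | 200 mM (held) | 200 mM (held) |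
| free catalyst | 21 mM | 84 mM | 42 mM | 42 mM |
| impurity | 6.6 mM | 6.6 mM | 6.6 mM | 6.6 mM |
| temperature | 38 °C | 54 °C |  |  |
| remark | run made earlier | run made earlier | at 60 °C throughout | at 60 °C until 10 min, from then on at 30 °C |
| time |  |  | 120 min | 30 min |

- red (time / min: left-handed product / %, right-handed product / %): 6.00: 20.7, 16.1; 20.0: 43.8, 35.8; 40.0: 52.2, 46.6; 80.0: 49.8, 49.5
- grey (time / min: left-handed product / %, right-handed product / %): 2.00: 27.2, 18.1; 4.00: 43.9, 39.2; 6.00: 49.9, 44.8; 12.0: 49.9, 48.8; 25.0: 47.6, 50.5

(each reading ± 1 percentage point)

- free catalyst is single-handed; left-handed substrate and right-handed substrate are mirror images of each other, charged as a racemate, each of them at the stated concentration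
- at the start none of reagent is dissolved
- steps that have been proposed: reagent + free catalyst + right-handed substrate -> free catalyst + right-handed product; reagent + free catalyst + left-handed substrate -> free catalyst + left-handed product; gas <-> reagent; free catalyst + impurity -> spent catalyst

1. The impurity can take at worst 6.6 mM of the free catalyst, and since the readings do not time this, I counted it as done from the start, leaving 35.4 mM in elm and cedar and 14.4 mM in red.

2. Between its first two readings, grey consumed reagent at a read pace of 0.302 M min⁻¹, and I estimated that at this pace the need of 1.60 M in cedar takes about 5.29 min, less than cedar's 10 min of heat; I therefore assumed that supply was no obstacle to the last traces.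

3. With reagent supplied, I treated each substrate as decaying pseudo-first-order. The red reading at 20.0 min gives 0.0629 min⁻¹ for the right-handed substrate, which I scaled by catalyst to 0.155 min⁻¹. I used that rate throughout, although cedar's 60 °C stands above red's 38 °C and its 30 °C below.

4. Let x and y be the fractions of right-handed and left-handed substrate remaining. Both steps use the same reagent and free catalyst, which cancel in the ratio of their rates, so at one temperature d ln y / d ln x is constant, and integrating gives y = x^S, with S the selectivity factor, ln y / ln x. The first readings give 1.38 in red and 1.75 in grey, and I used their mean as a reading, 1.56, which for cedar, with its change of temperature, was an approximation of mine. The left-handed share is then (​1 − y)/(2 − x − y).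

5. For cedar I estimated x = 0.964%, so the share came to 50.2%. For elm, with an estimated x of <0.001%, it came to 50.0%. The gap of 0.20 percentage points is less than the margin of 2 points, so I answered neither.

The forecast also said neither, with 50% for elm and 50.2% for cedar, since “Only about 1% right-handed substrate at most remains”.

The simulation gives neither, with 50.0% for elm and 50.1% for cedar.

    reagent + free catalyst + right-handed substrate → free catalyst + right-handed product (k = 1.10 M⁻² s⁻¹, Ea = 37.0 kJ mol⁻¹)
    reagent + free catalyst + left-handed substrate → free catalyst + left-handed product (k = 1.90 M⁻² s⁻¹, Ea = 43.0 kJ mol⁻¹)
    gas ⇌ reagent, rate k3*(csat - [reagent]) (kL = 0.0520 s⁻¹)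
    free catalyst + impurity → spent catalyst (k = 67.0 M⁻¹ s⁻¹, Ea = 48.0 kJ mol⁻¹)
    (constants at 60 °C)

In cedar, the half-life of the right-handed substrate by its own step was 5.6 min at 30.0 min, shorter than the 20.0 min of cold stirring. At the end, 0.29% of its charge remained, which through S gives 50.1% against the simulated 50.1%. A further flask like cedar, but with 0.011 M of free catalyst, kept 45% of its right-handed substrate; the same S gives 56.4%, and that flask stood at 56.8%.

The data are calculated on assumed constants; the scatter is artificial.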